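The benzene ring of the target bears oxygen at C1 and C3 and its single carbon branch at C5, the substitution pattern of a 5-substituted cyclohexane-1,3-dione. That dione is disconnected into an enone (C5, C6, C1, C2) and a malonate (C3, C4). In one operation a Michael addition followed by a Claisen closure forms C4–C5 and C2–C3 and closes the carbocycle while it is still saturated. The enone partner is (E)-5-(2-henicosyl-1,3-dioxolan-2-yl)pent-3-en-2-one, with the side-chain ketone (C2') masked as a dioxolane; it is made from docosanoic acid in four steps. Ester and ketal are then removed together, and catalytic dehydrogenation delivers the resorcinol.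

Key step: step 5

Remark: diones 13–16 and F3 are drawn as diketo tautomers although they should be largely enolised; the annulation product is a vinylogous acid, so the base in step 5 is used in a full equivalent.

Step 1
Reactants: 1 docosanoic acid; 2 potassium methyl malonate (KO2CCH2CO2Me)
Product: 5 methyl 3-oxotetracosanoate, via 1-docosanoylimidazole 3 (not isolated), via 2-(methoxycarbonyl)-3-oxotetracosanoic acid 4 (not isolated)
Conditions: 1,1'-carbonyldiimidazole (CDI), THF, 40 °C; then 2, MgCl2, Et3N, MeCN–THF, rt to 45 °C; aq. HCl work-up
Reagents that add atoms: none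
Why: Masamune–Brooks homologation, in which the acyl imidazolide C-acylates the magnesium enolate of the malonate half-ester and the acylmalonic half-ester loses CO2 on acidic work-up, a mild one-pot route from a fatty acid to its β-keto ester.

Step 2
Reactants: 5 methyl 3-oxotetracosanoate
Product: 6 methyl 2-(2-henicosyl-1,3-dioxolan-2-yl)acetate
Conditions: HOCH2CH2OH, p-TsOH·H2O (cat.), toluene, reflux, Dean–Stark
Reagents that add atoms: ethylene glycol, OCCO
Why: Acid-catalysed ketalisation with azeotropic removal of water converts the ketone of the β-keto ester into its dioxolane while the methyl ester remains a spectator.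

Step 3
Reactants: 6 methyl 2-(2-henicosyl-1,3-dioxolan-2-yl)acetate
Product: 7 2-(2-henicosyl-1,3-dioxolan-2-yl)ethan-1-ol
Conditions: LiAlH4, THF, 0 °C to rt; aq. NaOH work-up
Reagents that add atoms: none
Why: Hydride reduction of the ester to the primary alcohol at ambient temperature avoids a low-temperature partial reduction of a poorly soluble long-chain ester, and the basic work-up leaves the ketal intact.

Step 4
Reactants: 7 2-(2-henicosyl-1,3-dioxolan-2-yl)ethan-1-ol; 8 1-(triphenylphosphoranylidene)propan-2-one
Product: 10 (E)-5-(2-henicosyl-1,3-dioxolan-2-yl)pent-3-en-2-one, via 2-(2-henicosyl-1,3-dioxolan-2-yl)acetaldehyde 9 (not isolated)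
Conditions: Dess–Martin periodinane, pyridine, CH2Cl2, 0 °C to rt; then 8, CH2Cl2, 40 °C
Reagents that add atoms: none
Why: Dess–Martin oxidation followed in the same flask by a Wittig reaction with a ketone-stabilised ylide, so that the elimination-prone β-ketal aldehyde is consumed as it forms in a buffered, non-basic medium and the stabilised ylide delivers the E-alkene.

Step 5
Reactants: 10 (E)-5-(2-henicosyl-1,3-dioxolan-2-yl)pent-3-en-2-one; 11 dimethyl malonate
Product: 13 methyl trans-2-[(2-henicosyl-1,3-dioxolan-2-yl)methyl]-4,6-dioxocyclohexane-1-carboxylate (racemic), via dimethyl 2-[1-(2-henicosyl-1,3-dioxolan-2-yl)-4-oxopentan-2-yl]propanedioate 12 (not isolated)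
Conditions: NaOMe (1.05 equiv), 11 (1.2 equiv), MeOH–THF, rt, then 65 °C; AcOH (aq), 0 °C
Reagents that add atoms: none
Why: Sodiomalonate adds to the β-carbon of enone 10 (new bond C4–C5, resorcinol numbering), adduct 12 equilibrates to its methyl-ketone enolate, and that carbon attacks one malonate ester with loss of methoxide (new bond C2–C3); the cyclic 1,3-dione is then deprotonated, which makes the sequence irreversible and consumes the full equivalent of base. The closest known reaction type is the Michael–Claisen annulation of alkenyl methyl ketones with malonic esters that gives 4-alkoxycarbonyl-5-alkylcyclohexane-1,3-diones. The six-membered carbocycle closes in the 6-(enolendo)-exo-trig mode, because both enolate carbons become ring atoms while the ester carbonyl oxygen stays outside the ring. The side-chain-bearing centre forms by attack on either face of the flat enone and is racemic, whereas the ester-bearing centre is epimerisable through the β-keto ester enol and should settle trans to its neighbour under thermodynamic control; both centres are erased later. The selectivity needed is conjugate addition ahead of γ-deprotonation of 10, secured by having all base present as the soft, weakly basic malonate anion (malonate in slight excess over NaOMe), by the unhindered E-enone, and by the cyclic ketal, whose oxygen would remain tethered and could re-add if it were expelled. The regiochemistry of ring closure is fixed by ring size, since only the methyl terminus of the ketone can reach an ester through a six-membered transition state.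

Step 6
Reactants: 13 methyl trans-2-[(2-henicosyl-1,3-dioxolan-2-yl)methyl]-4,6-dioxocyclohexane-1-carboxylate
Product: 16 5-(2-oxotricosyl)cyclohexane-1,3-dione, via trans-2-[(2-henicosyl-1,3-dioxolan-2-yl)methyl]-4,6-dioxocyclohexane-1-carboxylic acid 14 (not isolated), via 5-[(2-henicosyl-1,3-dioxolan-2-yl)methyl]cyclohexane-1,3-dione 15 (not isolated)
Conditions: NaOH (aq), MeOH–THF, 65 °C; then HCl (aq) to pH 3, 50 °C; then HCl (aq) to pH 1, THF, 50 °C
Reagents that add atoms: water, O
Why: Saponification, decarboxylation of the β-keto acid through its cyclic transition state and acid-catalysed ketal hydrolysis run in one pot, and removing the carboxyl carbon while the ring is still saturated means that a carboxyl group and a 2-oxoalkyl chain never sit ortho on an arene, where they would lactonise to an isocoumarin.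

Step 7
Reactants: 16 5-(2-oxotricosyl)cyclohexane-1,3-dione
Product: 17 5-(2'-oxotricosyl)resorcinol [1-(3,5-dihydroxyphenyl)tricosan-2-one]
Conditions: Pd/C (10 wt% Pd on carbon, cat.), triglyme, 190 °C, N2 sweep
Reagents that add atoms: none
Why: Catalytic dehydrogenation of a cyclohexane-1,3-dione to a resorcinol, the reaction type used to make resorcinol itself, in which loss of H2 across C4–C5 gives a dienone that tautomerises to the arene, while the isolated side-chain ketone meets no oxidant or halogen.

Compound list
1 | docosanoic acid | CCCCCCCCCCCCCCCCCCCCCC(=O)O | starting material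
2 | potassium methyl malonate (potassium 3-methoxy-3-oxopropanoate) | COC(=O)CC(=O)[O-].[K+] | starting material
3 | 1-docosanoylimidazole | CCCCCCCCCCCCCCCCCCCCCC(=O)n1ccnc1 | intermediate
4 | 2-(methoxycarbonyl)-3-oxotetracosanoic acid (racemic) | CCCCCCCCCCCCCCCCCCCCCC(=O)C(C(=O)O)C(=O)OC | intermediate
5 | methyl 3-oxotetracosanoate | CCCCCCCCCCCCCCCCCCCCCC(=O)CC(=O)OC | intermediate
6 | methyl 2-(2-henicosyl-1,3-dioxolan-2-yl)acetate | CCCCCCCCCCCCCCCCCCCCCC1(CC(=O)OC)OCCO1 | intermediate
7 | 2-(2-henicosyl-1,3-dioxolan-2-yl)ethan-1-ol | CCCCCCCCCCCCCCCCCCCCCC1(CCO)OCCO1 | intermediate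
8 | 1-(triphenylphosphoranylidene)propan-2-one | CC(=O)C=P(c1ccccc1)(c1ccccc1)c1ccccc1 | starting material
9 | 2-(2-henicosyl-1,3-dioxolan-2-yl)acetaldehyde | CCCCCCCCCCCCCCCCCCCCCC1(CC=O)OCCO1 | intermediate
10 | (E)-5-(2-henicosyl-1,3-dioxolan-2-yl)pent-3-en-2-one | CCCCCCCCCCCCCCCCCCCCCC1(C/C=C/C(C)=O)OCCO1 | intermediate
11 | dimethyl malonate | COC(=O)CC(=O)OC | starting material
12 | dimethyl 2-[1-(2-henicosyl-1,3-dioxolan-2-yl)-4-oxopentan-2-yl]propanedioate (racemic) | CCCCCCCCCCCCCCCCCCCCCC1(CC(CC(C)=O)C(C(=O)OC)C(=O)OC)OCCO1 | intermediate
13 | methyl trans-2-[(2-henicosyl-1,3-dioxolan-2-yl)methyl]-4,6-dioxocyclohexane-1-carboxylate (racemic, one enantiomer drawn) | O=C1CC(=O)[C@@H](C(=O)OC)[C@H](CC2(CCCCCCCCCCCCCCCCCCCCC)OCCO2)C1 | intermediate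
14 | trans-2-[(2-henicosyl-1,3-dioxolan-2-yl)methyl]-4,6-dioxocyclohexane-1-carboxylic acid (racemic, one enantiomer drawn) | O=C1CC(=O)[C@@H](C(=O)O)[C@H](CC2(CCCCCCCCCCCCCCCCCCCCC)OCCO2)C1 | intermediate
15 | 5-[(2-henicosyl-1,3-dioxolan-2-yl)methyl]cyclohexane-1,3-dione (achiral) | O=C1CC(=O)CC(CC2(CCCCCCCCCCCCCCCCCCCCC)OCCO2)C1 | intermediate
16 | 5-(2-oxotricosyl)cyclohexane-1,3-dione (achiral) | CCCCCCCCCCCCCCCCCCCCCC(=O)CC1CC(=O)CC(=O)C1 | intermediate
17 | 5-(2'-oxotricosyl)resorcinol | CCCCCCCCCCCCCCCCCCCCCC(=O)Cc1cc(O)cc(O)c1 | target

Total step count: 7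
Longest linear sequence: 7 steps (1 to 17)

Steps most likely to fail

Step 5. Base-induced γ-deprotonation of the enone, with deconjugation or opening of the dioxolane, may compete with conjugate addition. The Michael adduct may also revert before it cyclises. The fallback uses the complementary Michael–Claisen pairing, in which the acceptor is a less γ-acidic enoate and the donor carries the methyl ketone. It sets out from alcohol 7 and comes back at 13. Alcohol 7 is oxidised as in step 4 and aldehyde 9 is trapped with methyl (triphenylphosphoranylidene)acetate to give methyl (E)-4-(2-henicosyl-1,3-dioxolan-2-yl)but-2-enoate F1. Heating F1 with methyl acetoacetate and NaOMe in MeOH–THF should give, by conjugate addition of the acetoacetate carbanion, dimethyl 2-acetyl-3-[(2-henicosyl-1,3-dioxolan-2-yl)methyl]pentanedioate F2. The acetyl methyl enolate of F2 closes onto the terminal ester with loss of methanol and so returns to 13.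

Step 7. Hydrogen transfer between substrate molecules on the catalyst may cause disproportionation, and hydrogenolytic loss of a ring oxygen would lead to a monophenol. The fallback is halogenation followed by dehydrohalogenation. It sets out from 16 and comes back at 17. One equivalent of Br2 in DMF at 0 °C should brominate the enolised dione, far more reactive than the side-chain ketone, to give 2-bromo-5-(2-oxotricosyl)cyclohexane-1,3-dione F3. Warming the same solution lets the HBr present shift the bromine to C4 and then eliminates HBr, giving 17.

Step 4. A ketal oxygen may be lost from the β-ketal aldehyde by β-elimination before the sluggish ketone-stabilised ylide has reacted. The fallback builds the enone by cross-metathesis and involves no aldehyde. It sets out from docosanoic acid 1 and comes back at 10. Acid 1 is converted with CDI and MeNHOMe·HCl into the Weinreb amide N-methoxy-N-methyldocosanamide F4. Addition of CH2=CHCH2MgBr in THF at −20 °C should give pentacos-1-en-4-one F5. Ketalisation with Me3SiOCH2CH2OSiMe3 and catalytic Me3SiOTf in CH2Cl2 at −78 °C, conditions chosen to avoid migration of the double bond, gives 2-henicosyl-2-(prop-2-en-1-yl)-1,3-dioxolane F6. Cross-metathesis of F6 with but-3-en-2-one, using the second-generation Grubbs catalyst in CH2Cl2 at 40 °C, should give the E-enone 10.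

Further compounds
F1 | step 5 | methyl (E)-4-(2-henicosyl-1,3-dioxolan-2-yl)but-2-enoate | CCCCCCCCCCCCCCCCCCCCCC1(C/C=C/C(=O)OC)OCCO1
F2 | step 5 | dimethyl 2-acetyl-3-[(2-henicosyl-1,3-dioxolan-2-yl)methyl]pentanedioate (racemic mixture of diastereomers) | CCCCCCCCCCCCCCCCCCCCCC1(CC(CC(=O)OC)C(C(C)=O)C(=O)OC)OCCO1
F3 | step 7 | 2-bromo-5-(2-oxotricosyl)cyclohexane-1,3-dione (enolised at C2, no fixed configuration) | CCCCCCCCCCCCCCCCCCCCCC(=O)CC1CC(=O)C(Br)C(=O)C1
F4 | step 4 | N-methoxy-N-methyldocosanamide | CCCCCCCCCCCCCCCCCCCCCC(=O)N(C)OC
F5 | step 4 | pentacos-1-en-4-one | CCCCCCCCCCCCCCCCCCCCCC(=O)CC=C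
F6 | step 4 | 2-henicosyl-2-(prop-2-en-1-yl)-1,3-dioxolane | CCCCCCCCCCCCCCCCCCCCCC1(CC=C)OCCO1
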